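**Retrosynthetic overview**
1. Target 13 comes from Hg(II) unmasking of a 1,3-bis(methylsulfanyl)cyclohexene (a masked enone); the only ring, the cyclohexene, is closed at C3–C4.
2. The ring comes from intramolecular oxirane opening by a sulfur-stabilised allyl anion. Its precursor 10 comes from 1,3-bis(methylsulfanyl)allyllithium (an acrolein C1/C3 dianion equivalent) and the C4–C5–C6 bis-electrophile 6. C1–C6 is made first, then C3–C4, each joining an enone carbon that is normally electrophilic to an oxirane carbon.
3. Epoxy chloride 6 comes from (S)-2-nonadecylglycidol 5, made by Sharpless epoxidation of allylic alcohol 4; this sets C5, the only stereocentre.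
4. Alcohol 4 comes from the methallyl alcohol dianion and 1-bromooctadecane.

Assumption: the chain is n-nonadecyl and the target is (5S)-5-hydroxy-5-nonadecylcyclohex-2-en-1-one; compound 7 and LDA solution are taken as catalogue reagents (7 is otherwise two steps from epichlorohydrin, NaSMe and MeI).

**Step 1**
Reactants: 1 2-methylprop-2-en-1-ol; 2 1-bromooctadecane
Product: 4 2-methylidenehenicosan-1-ol, via methallyl alcohol dianion 3 (not isolated)
Conditions: n-BuLi (2.2 equiv), TMEDA (2.2 equiv), Et2O/hexane, 0 → 25 °C, 24 h; then 2 (0.9 equiv) in THF, −78 → 25 °C; H2O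
Reagents that add atoms: none
Why: O,C-dimetalation of methallyl alcohol gives an allyl anion that is far more nucleophilic at carbon than the lithium alkoxide, so the primary bromide is C-alkylated by SN2 (dianion alkylation), giving the 2-nonadecyl allylic alcohol in one step with no stereocentre formed.

**Step 2**
Reactants: 4 2-methylidenehenicosan-1-ol
Product: 5 [(2S)-2-nonadecyloxiran-2-yl]methanol
Conditions: Ti(OiPr)4 (10 mol%), L-(+)-DIPT (12 mol%), t-BuOOH (2 equiv, anhydrous), 4 Å MS, CH2Cl2, −20 °C; recrystallise from hexane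
Reagents that add atoms: tert-butyl hydroperoxide, CC(C)(C)OO
Why: Katsuki–Sharpless asymmetric epoxidation of a 2-alkyl allylic alcohol; L-(+)-tartrate delivers oxygen to the face that gives the (S)-2-alkylglycidol (same sense as (S)-glycidol from allyl alcohol), which sets C5, and the waxy product can be recrystallised to raise the ee.

**Step 3**
Reactants: 5 [(2S)-2-nonadecyloxiran-2-yl]methanol
Product: 6 (2R)-2-(chloromethyl)-2-nonadecyloxirane
Conditions: PPh3 (1.3 equiv), CCl4, NaHCO3 (0.2 equiv), reflux
Reagents that add atoms: tetrachloromethane, ClC(Cl)(Cl)Cl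
Why: Appel chlorination of the primary alcohol under buffered conditions leaves the oxirane and every bond to the stereocentre intact (the descriptor changes from S to R only through CIP priorities), as is routine for 2,3-epoxy alcohols.

**Step 4**
Reactants: 6 (2R)-2-(chloromethyl)-2-nonadecyloxirane; 7 2-methoxy-1,3-bis(methylsulfanyl)propane
Product: 10 (2R)-2-[2,4-bis(methylsulfanyl)but-3-en-1-yl]-2-nonadecyloxirane (mixture at C–S and C=C), via 1,3-bis(methylsulfanyl)allyllithium 8 (not isolated), via lithium chlorohydrin alkoxide 9 (not isolated)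
Conditions: 7 (1.0 equiv), LDA (2.0 equiv), THF, −78 → 0 °C; then 6 (1.05 equiv), −78 → 25 °C; aqueous work-up, Et3N-deactivated SiO2
Reagents that add atoms: none
Why: LDA eliminates methoxide from 7 and deprotonates to give the symmetric sulfur-stabilised allyl anion, which opens the oxirane at its unsubstituted CH2 by SN2 (the neopentyl-type CH2Cl is inert) to form C1–C6, and on warming the tertiary alkoxide displaces chloride (epichlorohydrin-type relay, intramolecular Williamson closure) so the oxirane moves to the C4 side without touching the stereocentre.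

**Step 5**
Reactants: 10 (2R)-2-[2,4-bis(methylsulfanyl)but-3-en-1-yl]-2-nonadecyloxirane
Product: 13 (5S)-5-hydroxy-5-nonadecylcyclohex-2-en-1-one, via lithiated epoxide 11 (not isolated), via cyclohexenyl bis-sulfide 12 (not isolated)
Conditions: s-BuLi (0.95 equiv), THF (0.01 M), −78 °C then → −20 °C; AcOH (1.0 equiv), −78 °C; then HgCl2 (2.5 equiv), CaCO3 (3 equiv), MeCN/H2O 4:1, 25 °C
Reagents that add atoms: water, O
Why: Proposed new method: amine-free remetalation of the doubly activated allylic C–H regenerates a 1,3-bis(methylsulfanyl)allyl anion whose unsubstituted terminus opens the oxirane at its primary carbon (six-membered endo SN2; the exo mode would need SN2 at the quaternary carbon and attack through the substituted terminus would give three- or four-membered rings), forming C3–C4 and the ring; the carbon alkylated first bears no hydrogen and so becomes C1=O on Hg(II)-assisted vinyl sulfide hydrolysis with β-loss of the second MeS group, which maps the step-2 stereocentre onto (S) provided 12 is never deprotonated to its symmetric allyl anion (hence sub-stoichiometric base, no amine, high dilution, acid quench before unmasking); the closest known reactions are the sequential C1/C3 alkylation of this reagent and the Stork epoxynitrile cyclisation at the less substituted oxirane carbon.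

**Compound list**
1 | 2-methylprop-2-en-1-ol (methallyl alcohol) | CC(=C)CO | starting material
2 | 1-bromooctadecane | CCCCCCCCCCCCCCCCCCBr | starting material
3 | dilithium salt of the methallyl alcohol O,C-dianion | [Li+].[Li+].[CH2-]C(=C)C[O-] | intermediate
4 | 2-methylidenehenicosan-1-ol | CCCCCCCCCCCCCCCCCCCC(=C)CO | intermediate
5 | [(2S)-2-nonadecyloxiran-2-yl]methanol | CCCCCCCCCCCCCCCCCCC[C@]1(CO)CO1 | intermediate
6 | (2R)-2-(chloromethyl)-2-nonadecyloxirane | CCCCCCCCCCCCCCCCCCC[C@]1(CCl)CO1 | intermediate
7 | 2-methoxy-1,3-bis(methylsulfanyl)propane | COC(CSC)CSC | starting material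
8 | 1,3-bis(methylsulfanyl)allyllithium | [Li+].CS[CH-]C=CSC | intermediate
9 | lithium (2R)-1-chloro-4,6-bis(methylsulfanyl)-2-nonadecylhex-5-en-2-olate | CCCCCCCCCCCCCCCCCCC[C@]([O-])(CCl)CC(SC)C=CSC.[Li+] | intermediate
10 | (2R)-2-[2,4-bis(methylsulfanyl)but-3-en-1-yl]-2-nonadecyloxirane | CCCCCCCCCCCCCCCCCCC[C@]1(CO1)CC(SC)C=CSC | intermediate
11 | lithium 1,3-bis(methylsulfanyl)-1-{[(2R)-2-nonadecyloxiran-2-yl]methyl}prop-2-en-1-ide | CCCCCCCCCCCCCCCCCCC[C@]1(CO1)C[C-](SC)C=CSC.[Li+] | intermediate
12 | (1S)-3,5-bis(methylsulfanyl)-1-nonadecylcyclohex-3-en-1-ol (C5 epimers; formed as its lithium alkoxide, neutralised by AcOH) | CCCCCCCCCCCCCCCCCCC[C@]1(O)CC(SC)C=C(SC)C1 | intermediate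
13 | (5S)-5-hydroxy-5-nonadecylcyclohex-2-en-1-one | CCCCCCCCCCCCCCCCCCC[C@]1(O)CC=CC(=O)C1 | target

**Summary**
Total step count: 5. Longest linear sequence: 5 (1 → 4 → 5 → 6 → 10 → 13).

**Steps most likely to fail**

Step 5 (ring closure and unmasking). The anion may attack through its substituted terminus, fail to cyclise, or the cyclised sulfide 12 may be deprotonated, which scrambles C1/C3 and erodes ee; the product can also dehydrate to 3-nonadecylphenol. The fallback sets out from 6 and returns at 13, closing the ring by aldol condensation instead. 2-Lithio-2-methyl-1,3-dithiane (THF/DMPU) opens the oxirane CH2 of 6 to give lithium (2R)-1-chloro-2-[(2-methyl-1,3-dithian-2-yl)methyl]henicosan-2-olate F1, which closes on warming to (2R)-2-[(2-methyl-1,3-dithian-2-yl)methyl]-2-nonadecyloxirane F2. 2-Lithio-1,3-dithiane then opens F2 to (2S)-1-(1,3-dithian-2-yl)-2-[(2-methyl-1,3-dithian-2-yl)methyl]henicosan-2-ol F3. MeI/CaCO3 in aqueous MeCN unmasks both carbonyls to (3S)-3-hydroxy-3-(2-oxopropyl)docosanal F4. Catalytic pyrrolidine/AcOH gives the six-membered aldol (5S)-3,5-dihydroxy-5-nonadecylcyclohexan-1-one F5, which loses water to 13. The other aldol modes would give four-membered rings, and the acetyl unit sits on the original oxirane CH2 (C6) as in the main route.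

Step 4 (allyl anion opening of the 2,2-disubstituted oxirane). The delocalised anion may react sluggishly, transfer a proton, or add twice. The fallback sets out from 6 and returns at 13, closing the ring by metathesis. 1-Lithio-1-methoxyallene (an acryloyl anion equivalent) opens 6 to lithium (2R)-1-chloro-4-methoxy-2-nonadecylhexa-4,5-dien-2-olate F6, which closes to (2R)-2-(2-methoxybuta-2,3-dien-1-yl)-2-nonadecyloxirane F7. VinylMgBr with catalytic CuI opens F7 to (4S)-4-(2-methoxybuta-2,3-dien-1-yl)tricos-1-en-4-ol F8. Dilute aqueous acid gives (5S)-5-hydroxy-5-(prop-2-en-1-yl)tetracos-1-en-3-one F9, and Grubbs II ring-closing metathesis gives 13.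

Step 1 (dianion alkylation). Dimetalation may be incomplete, or the long-chain bromide may undergo E2 elimination. The fallback sets out from 2 and returns at 4. Magnesium converts 2 into octadecylmagnesium bromide F10, which undergoes copper-catalysed SN2′ coupling with methyl 2-(bromomethyl)acrylate to give methyl 2-methylidenehenicosanoate F11; DIBAL-H reduction of F11 gives 4.

**Further compounds**
F1 | step 5 | lithium (2R)-1-chloro-2-[(2-methyl-1,3-dithian-2-yl)methyl]henicosan-2-olate | CCCCCCCCCCCCCCCCCCC[C@]([O-])(CCl)CC1(C)SCCCS1.[Li+]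
F2 | step 5 | (2R)-2-[(2-methyl-1,3-dithian-2-yl)methyl]-2-nonadecyloxirane | CCCCCCCCCCCCCCCCCCC[C@]1(CO1)CC2(C)SCCCS2
F3 | step 5 | (2S)-1-(1,3-dithian-2-yl)-2-[(2-methyl-1,3-dithian-2-yl)methyl]henicosan-2-ol | CCCCCCCCCCCCCCCCCCC[C@](O)(CC1SCCCS1)CC1(C)SCCCS1
F4 | step 5 | (3S)-3-hydroxy-3-(2-oxopropyl)docosanal | CCCCCCCCCCCCCCCCCCC[C@](O)(CC=O)CC(C)=O
F5 | step 5 | (5S)-3,5-dihydroxy-5-nonadecylcyclohexan-1-one (C3 epimers) | CCCCCCCCCCCCCCCCCCC[C@]1(O)CC(O)CC(=O)C1
F6 | step 4 | lithium (2R)-1-chloro-4-methoxy-2-nonadecylhexa-4,5-dien-2-olate | CCCCCCCCCCCCCCCCCCC[C@]([O-])(CCl)CC(OC)=C=C.[Li+]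
F7 | step 4 | (2R)-2-(2-methoxybuta-2,3-dien-1-yl)-2-nonadecyloxirane | CCCCCCCCCCCCCCCCCCC[C@]1(CO1)CC(OC)=C=C
F8 | step 4 | (4S)-4-(2-methoxybuta-2,3-dien-1-yl)tricos-1-en-4-ol | CCCCCCCCCCCCCCCCCCC[C@](O)(CC=C)CC(OC)=C=C
F9 | step 4 | (5S)-5-hydroxy-5-(prop-2-en-1-yl)tetracos-1-en-3-one | CCCCCCCCCCCCCCCCCCC[C@](O)(CC=C)CC(=O)C=C
F10 | step 1 | octadecylmagnesium bromide | CCCCCCCCCCCCCCCCCC[Mg]Br
F11 | step 1 | methyl 2-methylidenehenicosanoate | CCCCCCCCCCCCCCCCCCCC(=C)C(=O)OC
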